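The γ-lactone ring (O1, C2=O, C3, C4, C5) holds oxygen on C3 and on C5 in a 1,3-relationship, trans across the ring and therefore syn along the open C2–C6 chain. The plan cuts the C5–O1 bond and remakes it by tethering: a tert-butyl carbonate on O3 reaches a terminal alkene under IBr. One operation thus forms the C5–O bond, sets C5 relative to C3 through a temporary six-membered cyclic carbonate spanning O3 and C5, and leaves iodine on C6 as the handle for phenyl. The precursor is the homoallylic carbonate methyl (R)-2-(tert-butoxycarbonyloxy)pent-4-enoate, whose single stereocentre comes from methyl (R)-glycidate.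

Key step: step 3

Remark: the lactone is numbered O1, C2(=O), C3, C4, C5 with the benzylic carbon as C6; the target is read as (3R,5R), the trans-3,5 isomer, and commercial solutions of vinylmagnesium bromide and phenyllithium are used as bought.

Step 1
Reactants: 1 methyl (R)-oxirane-2-carboxylate (methyl (R)-glycidate); 2 vinylmagnesium bromide
Product: 3 methyl (R)-2-hydroxypent-4-enoate
Conditions: CuI (10 mol %), THF, −78 °C; sat. aq NH4Cl
Reagents that add atoms: vinylmagnesium bromide (2), C=C[Mg]Br
Why: Copper-catalysed Grignard opening of a glycidic ester in an SN2 sense at the unsubstituted ring carbon C3, which at −78 °C outruns addition to the methyl ester; the C2–O bond is not touched, so the (R) centre of 1 is carried over unchanged and no new stereocentre is formed.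

Step 2
Reactants: 3 methyl (R)-2-hydroxypent-4-enoate; 4 di-tert-butyl dicarbonate
Product: 5 methyl (R)-2-[(tert-butoxycarbonyl)oxy]pent-4-enoate
Conditions: Boc2O, DMAP (cat.), MeCN, 0 °C to rt
Reagents that add atoms: di-tert-butyl dicarbonate (4), CC(C)(C)OC(=O)OC(=O)OC(C)(C)C
Why: DMAP-catalysed O-acylation of the secondary hydroxyl by Boc2O gives the mixed tert-butyl carbonate with no bond to the stereocentre broken, and the alkene and methyl ester are inert to these neutral conditions.

Step 3
Reactants: 5 methyl (R)-2-[(tert-butoxycarbonyl)oxy]pent-4-enoate
Product: 8 methyl (4R,6S)-6-(iodomethyl)-2-oxo-1,3-dioxane-4-carboxylate, via iodiranium bromide 6 (not isolated), via tert-butoxydioxanylium bromide 7 (not isolated)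
Conditions: IBr, PhMe, −85 °C; aq Na2S2O3/NaHCO3
Reagents that add atoms: iodine monobromide, IBr
Why: IBr reversibly adds I+ to the terminal alkene to give iodiranium ion 6, the carbonyl oxygen of the tert-butyl carbonate opens it anti at the internal carbon (C5 of the future lactone) to give cyclic cation 7, and loss of the tert-butyl group as 2-methylpropene leaves the neutral carbonate. The closest known reaction type is the iodocarbonate cyclisation of homoallylic tert-butyl carbonates to syn-1,3-diol derivatives in its low-temperature IBr variant. The 1,3-dioxan-2-one ring closes in a 6-exo mode by attack at the more substituted alkene carbon, the 7-endo alternative not being competitive. The new stereocentre (C6 of the dioxanone, C5 of the lactone) is controlled by the carbinol centre inherited from 1 through a chair-like transition state in which CO2Me and the developing CH2I group are both equatorial, which gives the cis-4,6 ring and hence the syn O3/O5 pair. The step needs this 1,3-syn diastereoselectivity and chemoselectivity for the carbonate over the ester carbonyl (which could close 5-exo to an iodolactone); reversible iodiranium formation at −85 °C secures the first, and the higher nucleophilicity of the carbonate oxygen together with the easy loss of tert-butyl compared with methyl (the reason the ester is kept as its methyl ester) secures the second.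

Step 4
Reactants: 8 methyl (4R,6S)-6-(iodomethyl)-2-oxo-1,3-dioxane-4-carboxylate
Product: 10 methyl (R)-2-hydroxy-3-[(S)-oxiran-2-yl]propanoate, via iodohydrin diol ester 9 (not isolated)
Conditions: K2CO3, MeOH, 0 °C to rt
Reagents that add atoms: none
Why: Carbonate methanolysis (base-catalysed transesterification to dimethyl carbonate) frees the C5 oxygen, whose alkoxide displaces the adjacent primary iodide in an intramolecular Williamson closure (3-exo-tet) that breaks only the C6–I bond, so C5 keeps its configuration and the syn relationship to C3 is preserved, while any lactone formed reversibly by the same alkoxide is reopened by methoxide and the methyl ester only exchanges degenerately with the solvent.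

Step 5
Reactants: 10 methyl (R)-2-hydroxy-3-[(S)-oxiran-2-yl]propanoate; 11 phenyllithium
Product: 13 (3R,5R)-5-benzyl-3-hydroxyoxolan-2-one, via dihydroxy ester 12 (not isolated)
Conditions: Ph2CuLi (3 equiv, from 11 and CuI), Et2O, −40 to 0 °C; sat. aq NH4Cl; then TsOH·H2O (cat.), CH2Cl2, rt
Reagents that add atoms: phenyllithium (11), [Li]c1ccccc1, delivered as lithium diphenylcuprate, [Li+].c1ccccc1[Cu-]c1ccccc1
Why: Gilman cuprate opening of a terminal epoxide by SN2 attack at the unsubstituted carbon C6 touches neither stereocentre and spares the ester, one equivalent of the reagent being spent on the free hydroxyl, and the C5 alkoxide of 12 then lactonises 5-exo-trig onto the methyl ester, which the acid treatment of the crude product completes.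

Step 6
Reactants: 13 (3R,5R)-5-benzyl-3-hydroxyoxolan-2-one; 14 3,4-dimethoxybenzoyl chloride
Product: 15 (3R,5R)-5-benzyl-2-oxooxolan-3-yl 3,4-dimethoxybenzoate (trichoderolide F)
Conditions: pyridine, DMAP (cat.), CH2Cl2, 0 °C to rt
Reagents that add atoms: 3,4-dimethoxybenzoyl chloride (14), COc1ccc(C(Cl)=O)cc1OC
Why: DMAP-catalysed acylation of the secondary C3 hydroxyl by the aroyl chloride (nucleophilic acyl substitution) forms the ester at oxygen only, so both ring stereocentres are carried into the target unchanged and the mild pyridine base avoids enolisation at C3.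

Compound list
1 | methyl (R)-oxirane-2-carboxylate (methyl (R)-glycidate) | COC(=O)[C@H]1CO1 | starting material
2 | vinylmagnesium bromide | C=C[Mg]Br | starting material
3 | methyl (R)-2-hydroxypent-4-enoate | COC(=O)[C@H](O)CC=C | intermediate
4 | di-tert-butyl dicarbonate | CC(C)(C)OC(=O)OC(=O)OC(C)(C)C | starting material
5 | methyl (R)-2-[(tert-butoxycarbonyl)oxy]pent-4-enoate | COC(=O)[C@H](OC(=O)OC(C)(C)C)CC=C | intermediate
6 | methyl (R)-2-[(tert-butoxycarbonyl)oxy]-3-[(R)-iodiran-1-ium-2-yl]propanoate bromide (productive iodiranium ion, not isolated) | COC(=O)[C@H](OC(=O)OC(C)(C)C)C[C@@H]1C[I+]1.[Br-] | intermediate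
7 | (4R,6S)-2-tert-butoxy-6-(iodomethyl)-4-(methoxycarbonyl)-1,3-dioxan-2-ylium bromide (not isolated) | COC(=O)[C@H]1C[C@@H](CI)OC(OC(C)(C)C)=[O+]1.[Br-] | intermediate
8 | methyl (4R,6S)-6-(iodomethyl)-2-oxo-1,3-dioxane-4-carboxylate (cis) | COC(=O)[C@H]1C[C@@H](CI)OC(=O)O1 | intermediate
9 | methyl (2R,4S)-2,4-dihydroxy-5-iodopentanoate (not isolated) | COC(=O)[C@H](O)C[C@@H](CI)O | intermediate
10 | methyl (R)-2-hydroxy-3-[(S)-oxiran-2-yl]propanoate | COC(=O)[C@H](O)C[C@H]1CO1 | intermediate
11 | phenyllithium | [Li]c1ccccc1 | starting material
12 | methyl (2R,4R)-2,4-dihydroxy-5-phenylpentanoate (syn diol, not isolated) | COC(=O)[C@H](O)C[C@@H](Cc1ccccc1)O | intermediate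
13 | (3R,5R)-5-benzyl-3-hydroxyoxolan-2-one (trans) | O[C@@H]1C[C@@H](Cc2ccccc2)OC1=O | intermediate
14 | 3,4-dimethoxybenzoyl chloride | COc1ccc(C(Cl)=O)cc1OC | starting material
15 | (3R,5R)-5-benzyl-2-oxooxolan-3-yl 3,4-dimethoxybenzoate (trichoderolide F) | COc1ccc(C(=O)O[C@@H]2C[C@@H](Cc3ccccc3)OC2=O)cc1OC | target

Total step count: 6. Longest linear sequence: 6 steps (1 → 3 → 5 → 8 → 10 → 13 → 15).

Steps most likely to fail

Step 3. The closure may show poor facial selectivity, because CO2Me is only a weak equatorial anchor in the chair-like transition state, and the ester carbonyl may compete for the activated alkene. The fallback sets out from 3 and comes back at 10, and it relies on a different control element. Aminolysis of 3 with dimethylamine in methanol should give (R)-2-hydroxy-N,N-dimethylpent-4-enamide F1. Iodolactonisation of this amide with I2 in aqueous THF is steered by allylic 1,3-strain between the NMe2 group and the C2 substituent, a known route to 2,4-trans γ-lactones, and should give (3R,5S)-3-hydroxy-5-(iodomethyl)oxolan-2-one F2. K2CO3 in methanol then opens the lactone to iodohydrin 9, which closes to epoxy alcohol 10.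

Step 5. The cuprate may be consumed unproductively by the free hydroxyl, the lithium alkoxide of the α-hydroxy ester may aggregate and slow the epoxide opening, or lactonisation may stay incomplete. The fallback sets out from 10 and comes back at 13 by a protecting-group approach with catalytic copper. Silylation of 10 with TBSCl and imidazole in DMF should give methyl (R)-2-[(tert-butyldimethylsilyl)oxy]-3-[(S)-oxiran-2-yl]propanoate F3. PhMgBr with catalytic CuI in THF at −40 °C, the ester-tolerant conditions of step 1, should open the epoxide to methyl (2R,4R)-2-[(tert-butyldimethylsilyl)oxy]-4-hydroxy-5-phenylpentanoate F4. Catalytic TsOH closes this to (3R,5R)-5-benzyl-3-[(tert-butyldimethylsilyl)oxy]oxolan-2-one F5, and HF·pyridine in THF removes the silyl group to give 13.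

Step 4. The freed C5 alkoxide may partition towards lactonisation, the epoxide may be opened by methoxide on prolonged exposure, and the small water-soluble epoxy alcohol may be lost on isolation. The fallback sets out from 8 and comes back at 13, bypassing the epoxide. The carbonate is kept as the diol protecting group and the C6–phenyl bond is made directly at the primary iodide by an iron-catalysed Kumada-type coupling (PhMgBr added slowly, FeCl3 as catalyst, TMEDA, THF, 0 °C), whose radical pathway avoids β-elimination of the carbonate oxygen. This should give methyl (4R,6R)-6-benzyl-2-oxo-1,3-dioxane-4-carboxylate F6. K2CO3 in methanol then cleaves the carbonate to dihydroxy ester 12, and acidification with catalytic TsOH closes the lactone 13.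

Further compounds
F1 | step 3 | (R)-2-hydroxy-N,N-dimethylpent-4-enamide | CN(C)C(=O)[C@H](O)CC=C
F2 | step 3 | (3R,5S)-3-hydroxy-5-(iodomethyl)oxolan-2-one | O[C@@H]1C[C@@H](CI)OC1=O
F3 | step 5 | methyl (R)-2-[(tert-butyldimethylsilyl)oxy]-3-[(S)-oxiran-2-yl]propanoate | COC(=O)[C@H](O[Si](C)(C)C(C)(C)C)C[C@H]1CO1
F4 | step 5 | methyl (2R,4R)-2-[(tert-butyldimethylsilyl)oxy]-4-hydroxy-5-phenylpentanoate | COC(=O)[C@H](O[Si](C)(C)C(C)(C)C)C[C@@H](Cc1ccccc1)O
F5 | step 5 | (3R,5R)-5-benzyl-3-[(tert-butyldimethylsilyl)oxy]oxolan-2-one | CC(C)(C)[Si](C)(C)O[C@@H]1C[C@@H](Cc2ccccc2)OC1=O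
F6 | step 4 | methyl (4R,6R)-6-benzyl-2-oxo-1,3-dioxane-4-carboxylate | COC(=O)[C@H]1C[C@@H](Cc2ccccc2)OC(=O)O1
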